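## Retrosynthetic overview

1. Target 18 comes from trisilyl ether 17 by global desilylation; 17 comes from aldehyde 13 and arylmagnesium 16 (C–C bond at the carbinol carbon, Felkin–Anh control).
2. 13 comes from 10: the exocyclic C=CH2 on ring carbon C4 is converted to a cis CH2OH by hydroboration and then oxidised to CHO.
3. 10 comes from aldehyde 2 and dichloride 7 in one flask: chromium-catalysed asymmetric allylation, then closure of the oxolane (the only ring formed) by O-alkylation, which makes the O1–C5 (ring O–CH2) bond.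
4. Enabling feature: the 2-(chloromethyl)allyl unit of 7, ClCH2–C(CH2Cl)=CH–CH2OTBS. One CH2Cl becomes the allylmetal terminus and ends as the exocyclic =CH2; the γ-CH carries CH2OTBS to ring C3; the second CH2Cl on the central alkene carbon sits 1,5 to the new alkoxide oxygen, so ring O1–C2–C3–C4–C5 closes by 5-exo-tet displacement.
5. 7 comes from 1,3-dichloroacetone (Wittig, reduction, silylation); 2 and 15 come from vanillin and 4-bromo-2-methoxyphenol by silylation.

Key step: step 5

Remark: the antipode of the bis(oxazolinyl)carbazole ligand is taken to be the one that delivers the allyl group to the Si face of aldehyde 2 (2S carbinol); all descriptors below follow from this choice.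

## Route

Step 1
Reactants: 1 vanillin (4-hydroxy-3-methoxybenzaldehyde)
Product: 2 3-methoxy-4-(triisopropylsilyloxy)benzaldehyde
Conditions: TIPSCl, imidazole, DMF, rt
Reagents that add atoms: chlorotriisopropylsilane, CC(C)[Si](Cl)(C(C)C)C(C)C
Why: Imidazole-promoted O-silylation of the phenol gives an aryl TIPS ether that tolerates the later base and organometal steps and leaves the aldehyde free; no stereocentre is formed.

Step 2
Reactants: 3 1,3-dichloropropan-2-one; 4 ethyl (triphenyl-λ5-phosphanylidene)acetate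
Product: 5 ethyl 4-chloro-3-(chloromethyl)but-2-enoate
Conditions: toluene, 90 °C
Reagents that add atoms: none
Why: Wittig olefination of the symmetric ketone with the stabilised ylide should give the trisubstituted enoate, and since both groups on the new alkene carbon are CH2Cl no E/Z isomers can arise.

Step 3
Reactants: 5 ethyl 4-chloro-3-(chloromethyl)but-2-enoate
Product: 6 4-chloro-3-(chloromethyl)but-2-en-1-ol
Conditions: i-Bu2AlH (2.2 equiv), CH2Cl2, −78 °C; aq KNaC4H4O6 (Rochelle salt)
Reagents that add atoms: none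
Why: 1,2-Reduction of the α,β-unsaturated ester by i-Bu2AlH at low temperature should give the allylic alcohol while the allylic C–Cl bonds, which are inert to the aluminium hydride at −78 °C, are kept.

Step 4
Reactants: 6 4-chloro-3-(chloromethyl)but-2-en-1-ol
Product: 7 tert-butyl{[4-chloro-3-(chloromethyl)but-2-en-1-yl]oxy}dimethylsilane
Conditions: TBSCl, imidazole, CH2Cl2, 0 °C
Reagents that add atoms: tert-butylchlorodimethylsilane, CC(C)(C)[Si](C)(C)Cl
Why: O-Silylation of the primary alcohol gives a TBS ether that is a poor leaving group, which suppresses 1,4-elimination from the allylchromium species of the next step.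

Step 5
Reactants: 2 3-methoxy-4-(triisopropylsilyloxy)benzaldehyde; 7 tert-butyl{[4-chloro-3-(chloromethyl)but-2-en-1-yl]oxy}dimethylsilane (2 equiv)
Product: 10 tert-butyl{[(2S,3R)-2-[3-methoxy-4-(triisopropylsilyloxy)phenyl]-4-methylideneoxolan-3-yl]methoxy}dimethylsilane, via trimethylsilyl ether 8 (not isolated), via potassium alkoxide 9 (not isolated)
Conditions: CrCl2 (10 mol %), chiral 1,8-bis(oxazolinyl)carbazole ligand (12 mol %), Mn (2 equiv), TMSCl (1.2 equiv), i-Pr2NEt (0.3 equiv), THF, rt; then KOt-Bu (4 equiv), THF, 0 °C to rt, same flask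
Reagents that add atoms: none
Why: Divalent chromium inserts into one of the two equivalent allylic C–Cl bonds of 7, and the γ-substituted allylchromium (trivalent) reagent, held by the tridentate ligand, adds through its γ-carbon to the aldehyde in a closed six-membered chair transition state; TMSCl releases chromium as silyl ether 8, Mn returns it to the divalent state, and KOt-Bu then cleaves the O–Si bond so that potassium alkoxide 9 displaces the remaining allylic chloride. The closest known reaction type is the catalytic asymmetric Nozaki–Hiyama–Kishi allylation with 2-(halomethyl)allyl halides followed by Williamson cycloetherification to 3-methylideneoxolanes. The oxolane ring is closed in the 5-exo-tet mode by O-alkylation at the CH2Cl carbon, and direct SN2 and SN2′ attack lead to the same product because the two allylic termini are equivalent. The carbinol centre C2 is set by the ligand on chromium (Si-face delivery gives 2S), and C3 is set relative to it by the chair transition state with aryl and CH2OTBS pseudo-equatorial (anti adduct, hence 2,3-trans). The step needs γ- over α-attack of the allylmetal, which is the normal course for allylchromium reagents, and insertion of chromium into 7 and not into the allylic chloride of the adduct, which is secured by the excess of 7 and by the more hindered position of the chloride in the adduct.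

Step 6
Reactants: 10 tert-butyl{[(2S,3R)-2-[3-methoxy-4-(triisopropylsilyloxy)phenyl]-4-methylideneoxolan-3-yl]methoxy}dimethylsilane
Product: 12 [(3S,4R,5S)-4-[(tert-butyldimethylsilyloxy)methyl]-5-[3-methoxy-4-(triisopropylsilyloxy)phenyl]oxolan-3-yl]methanol, via B-alkyl-9-BBN adduct 11 (not isolated)
Conditions: 9-BBN (1.5 equiv), THF, 0 °C to rt; then H2O2 (30%), aq NaOAc, 0 °C
Reagents that add atoms: hydrogen peroxide, OO
Why: Anti-Markovnikov syn hydroboration of the 1,1-disubstituted exocyclic alkene should place boron on the terminal carbon and deliver hydrogen to the ring carbon from the face opposite the adjacent CH2OTBS group, so that the new CH2OH ends cis to it, and the C–B bond is oxidised with retention.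

Step 7
Reactants: 12 [(3S,4R,5S)-4-[(tert-butyldimethylsilyloxy)methyl]-5-[3-methoxy-4-(triisopropylsilyloxy)phenyl]oxolan-3-yl]methanol
Product: 13 (3R,4R,5S)-4-[(tert-butyldimethylsilyloxy)methyl]-5-[3-methoxy-4-(triisopropylsilyloxy)phenyl]oxolane-3-carbaldehyde
Conditions: Dess–Martin periodinane, pyridine, CH2Cl2, 0 °C; used crude at once
Reagents that add atoms: none
Why: Dess–Martin oxidation under buffered, non-basic conditions should give the aldehyde without epimerising its α-centre or opening the β-alkoxy aldehyde by elimination.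

Step 8
Reactants: 14 4-bromo-2-methoxyphenol
Product: 15 (4-bromo-2-methoxyphenoxy)triisopropylsilane
Conditions: TIPSCl, imidazole, DMF, rt
Reagents that add atoms: chlorotriisopropylsilane, CC(C)[Si](Cl)(C(C)C)C(C)C
Why: O-Silylation masks the phenol so that the aryl bromide can be converted into an organomagnesium reagent.

Step 9
Reactants: 13 (3R,4R,5S)-4-[(tert-butyldimethylsilyloxy)methyl]-5-[3-methoxy-4-(triisopropylsilyloxy)phenyl]oxolane-3-carbaldehyde; 15 (4-bromo-2-methoxyphenoxy)triisopropylsilane
Product: 17 (R)-[(3R,4R,5S)-4-[(tert-butyldimethylsilyloxy)methyl]-5-[3-methoxy-4-(triisopropylsilyloxy)phenyl]oxolan-3-yl][3-methoxy-4-(triisopropylsilyloxy)phenyl]methanol, via arylmagnesium bromide 16 (not isolated)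
Conditions: 15, Mg, THF, 50 °C; then 13, THF, −78 to −40 °C; aq NH4Cl
Reagents that add atoms: none
Why: Grignard addition to the α-branched aldehyde under Felkin–Anh control, with the more substituted ring carbon (the one bearing the cis CH2OTBS group) anti to the incoming aryl group, should give the R carbinol, and the six-membered magnesium chelate between the formyl oxygen and the ring oxygen predicts the same face.

Step 10
Reactants: 17 (R)-[(3R,4R,5S)-4-[(tert-butyldimethylsilyloxy)methyl]-5-[3-methoxy-4-(triisopropylsilyloxy)phenyl]oxolan-3-yl][3-methoxy-4-(triisopropylsilyloxy)phenyl]methanol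
Product: 18 4-[(2S,3R,4R)-4-[(R)-hydroxy(4-hydroxy-3-methoxyphenyl)methyl]-3-(hydroxymethyl)oxolan-2-yl]-2-methoxyphenol
Conditions: n-Bu4NF (3.3 equiv), AcOH (3.3 equiv), THF, 0 °C to rt
Reagents that add atoms: none
Why: Fluoride-mediated cleavage of the two aryl TIPS ethers and the primary TBS ether, buffered with AcOH so that the p-hydroxybenzylic alcohol neither ionises under acid nor forms a quinone methide under base, should free the target without touching a stereocentre.

## Compound list

1 | vanillin (4-hydroxy-3-methoxybenzaldehyde) | COc1cc(C=O)ccc1O | starting material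
2 | 3-methoxy-4-(triisopropylsilyloxy)benzaldehyde | COc1cc(C=O)ccc1O[Si](C(C)C)(C(C)C)C(C)C | intermediate
3 | 1,3-dichloropropan-2-one | ClCC(=O)CCl | starting material
4 | ethyl (triphenyl-λ5-phosphanylidene)acetate | CCOC(=O)C=P(c1ccccc1)(c1ccccc1)c1ccccc1 | starting material
5 | ethyl 4-chloro-3-(chloromethyl)but-2-enoate | CCOC(=O)C=C(CCl)CCl | intermediate
6 | 4-chloro-3-(chloromethyl)but-2-en-1-ol | OCC=C(CCl)CCl | intermediate
7 | tert-butyl{[4-chloro-3-(chloromethyl)but-2-en-1-yl]oxy}dimethylsilane | CC(C)(C)[Si](C)(C)OCC=C(CCl)CCl | intermediate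
8 | trimethylsilyl ether of (1S,2R)-2-[(tert-butyldimethylsilyloxy)methyl]-3-(chloromethyl)-1-[3-methoxy-4-(triisopropylsilyloxy)phenyl]but-3-en-1-ol | COc1cc([C@@H](O[Si](C)(C)C)[C@@H](CO[Si](C)(C)C(C)(C)C)C(=C)CCl)ccc1O[Si](C(C)C)(C(C)C)C(C)C | intermediate
9 | potassium (1S,2R)-2-[(tert-butyldimethylsilyloxy)methyl]-3-(chloromethyl)-1-[3-methoxy-4-(triisopropylsilyloxy)phenyl]but-3-en-1-olate | COc1cc([C@@H]([O-])[C@@H](CO[Si](C)(C)C(C)(C)C)C(=C)CCl)ccc1O[Si](C(C)C)(C(C)C)C(C)C.[K+] | intermediate
10 | tert-butyl{[(2S,3R)-2-[3-methoxy-4-(triisopropylsilyloxy)phenyl]-4-methylideneoxolan-3-yl]methoxy}dimethylsilane | COc1cc([C@H]2OCC(=C)[C@@H]2CO[Si](C)(C)C(C)(C)C)ccc1O[Si](C(C)C)(C(C)C)C(C)C | intermediate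
11 | 9-{[(3R,4R,5S)-4-[(tert-butyldimethylsilyloxy)methyl]-5-[3-methoxy-4-(triisopropylsilyloxy)phenyl]oxolan-3-yl]methyl}-9-borabicyclo[3.3.1]nonane | COc1cc([C@H]2OC[C@H](CB3C4CCCC3CCC4)[C@@H]2CO[Si](C)(C)C(C)(C)C)ccc1O[Si](C(C)C)(C(C)C)C(C)C | intermediate
12 | [(3S,4R,5S)-4-[(tert-butyldimethylsilyloxy)methyl]-5-[3-methoxy-4-(triisopropylsilyloxy)phenyl]oxolan-3-yl]methanol | COc1cc([C@H]2OC[C@H](CO)[C@@H]2CO[Si](C)(C)C(C)(C)C)ccc1O[Si](C(C)C)(C(C)C)C(C)C | intermediate
13 | (3R,4R,5S)-4-[(tert-butyldimethylsilyloxy)methyl]-5-[3-methoxy-4-(triisopropylsilyloxy)phenyl]oxolane-3-carbaldehyde | COc1cc([C@H]2OC[C@H](C=O)[C@@H]2CO[Si](C)(C)C(C)(C)C)ccc1O[Si](C(C)C)(C(C)C)C(C)C | intermediate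
14 | 4-bromo-2-methoxyphenol | COc1cc(Br)ccc1O | starting material
15 | (4-bromo-2-methoxyphenoxy)triisopropylsilane | COc1cc(Br)ccc1O[Si](C(C)C)(C(C)C)C(C)C | intermediate
16 | [3-methoxy-4-(triisopropylsilyloxy)phenyl]magnesium bromide | COc1cc([Mg]Br)ccc1O[Si](C(C)C)(C(C)C)C(C)C | intermediate
17 | (R)-[(3R,4R,5S)-4-[(tert-butyldimethylsilyloxy)methyl]-5-[3-methoxy-4-(triisopropylsilyloxy)phenyl]oxolan-3-yl][3-methoxy-4-(triisopropylsilyloxy)phenyl]methanol | COc1cc([C@H]2OC[C@H]([C@@H](O)c3ccc(O[Si](C(C)C)(C(C)C)C(C)C)c(OC)c3)[C@@H]2CO[Si](C)(C)C(C)(C)C)ccc1O[Si](C(C)C)(C(C)C)C(C)C | intermediate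
18 | 4-[(2S,3R,4R)-4-[(R)-hydroxy(4-hydroxy-3-methoxyphenyl)methyl]-3-(hydroxymethyl)oxolan-2-yl]-2-methoxyphenol | COc1cc([C@H]2OC[C@H]([C@@H](O)c3ccc(O)c(OC)c3)[C@@H]2CO)ccc1O | target

## Step count and risks

Total step count: 10. Longest linear sequence: 8 steps (steps 2, 3, 4, 5, 6, 7, 9, 10, from 1,3-dichloropropan-2-one).

Steps most likely to fail:

**Step 5.** What may go wrong: insufficient enantiofacial control in the chromium-mediated allyl transfer, or reduction of the second allylic chloride before the ring can close. Fallback: an auxiliary-controlled Evans syn-aldol with silver-assisted ring closure. It sets out from ester 5 (with aldehyde 2) and comes back at 10.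
- Zn/AcOH reductive deconjugation of 5 should give ethyl 3-(chloromethyl)but-3-enoate F1.
- LiOH hydrolysis gives 3-(chloromethyl)but-3-enoic acid F2.
- Activation with pivaloyl chloride/Et3N and acylation of lithiated (S)-4-benzyl-1,3-oxazolidin-2-one gives (4S)-4-benzyl-3-[3-(chloromethyl)but-3-enoyl]-1,3-oxazolidin-2-one F3.
- Enolisation with Bu2BOTf/i-Pr2NEt and addition of 2 at −78 °C should give the syn aldol (4S)-4-benzyl-3-[(2S)-3-(chloromethyl)-2-[(S)-hydroxy{3-methoxy-4-(triisopropylsilyloxy)phenyl}methyl]but-3-enoyl]-1,3-oxazolidin-2-one F4. The Z boron enolate reacts through a chair transition state on the face away from the benzyl group; this fixes the S carbinol and the syn relationship that corresponds to the 2,3-trans oxolane.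
- Ag2O in CH2Cl2 closes the oxolane at the allylic chloride to give (4S)-4-benzyl-3-{(2S,3S)-2-[3-methoxy-4-(triisopropylsilyloxy)phenyl]-4-methylideneoxolane-3-carbonyl}-1,3-oxazolidin-2-one F5.
- LiBH4 removes the auxiliary reductively to give {(2S,3R)-2-[3-methoxy-4-(triisopropylsilyloxy)phenyl]-4-methylideneoxolan-3-yl}methanol F6.
- TBSCl/imidazole then gives 10.

**Step 6.** What may go wrong: poor facial selectivity in the hydroboration of the exocyclic alkene, giving the epimer at the ring carbon. Fallback: set the same centre by hydrogen-atom transfer to a ring radical. It sets out from 10 and comes back at 12.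
- m-CPBA/NaHCO3 should give the spiro-epoxide tert-butyl{[(6S,7R)-6-[3-methoxy-4-(triisopropylsilyloxy)phenyl]-1,5-dioxaspiro[2.4]heptan-7-yl]methoxy}dimethylsilane F7; either spiro epimer serves.
- Cp2TiCl2/Mn (titanocene monochloride, trivalent titanium), collidine hydrochloride and 1,4-cyclohexadiene open the epoxide to the tertiary ring radical. This radical takes up hydrogen on the face away from the CH2OTBS group, a titanocene-mediated anti-Markovnikov reductive epoxide opening, and gives 12.

**Step 9.** What may go wrong: epimerisation of the α-centre of the aldehyde before addition, and poor facial selectivity at the formyl group. Fallback: reagent-controlled ketone reduction. It sets out from 13 and comes back at 17.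
- The mixture of carbinol epimers obtained from 13 and 16 is oxidised with Dess–Martin periodinane to the aryl ketone [(3R,4R,5S)-4-[(tert-butyldimethylsilyloxy)methyl]-5-[3-methoxy-4-(triisopropylsilyloxy)phenyl]oxolan-3-yl][3-methoxy-4-(triisopropylsilyloxy)phenyl]methanone F8.
- Corey–Bakshi–Shibata reduction with BH3·SMe2 and the Me-CBS oxazaborolidine (enantiomer delivering the required epimer; aryl as the large group) should give the R carbinol 17.

Further compounds
F1 | step 5 | ethyl 3-(chloromethyl)but-3-enoate | C=C(CCl)CC(=O)OCC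
F2 | step 5 | 3-(chloromethyl)but-3-enoic acid | C=C(CCl)CC(=O)O
F3 | step 5 | (4S)-4-benzyl-3-[3-(chloromethyl)but-3-enoyl]-1,3-oxazolidin-2-one | C=C(CCl)CC(=O)N1C(=O)OC[C@@H]1Cc1ccccc1
F4 | step 5 | (4S)-4-benzyl-3-[(2S)-3-(chloromethyl)-2-[(S)-hydroxy{3-methoxy-4-(triisopropylsilyloxy)phenyl}methyl]but-3-enoyl]-1,3-oxazolidin-2-one | COc1cc([C@@H](O)[C@@H](C(=O)N2C(=O)OC[C@@H]2Cc2ccccc2)C(=C)CCl)ccc1O[Si](C(C)C)(C(C)C)C(C)C
F5 | step 5 | (4S)-4-benzyl-3-{(2S,3S)-2-[3-methoxy-4-(triisopropylsilyloxy)phenyl]-4-methylideneoxolane-3-carbonyl}-1,3-oxazolidin-2-one | COc1cc([C@H]2OCC(=C)[C@@H]2C(=O)N3C(=O)OC[C@@H]3Cc3ccccc3)ccc1O[Si](C(C)C)(C(C)C)C(C)C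
F6 | step 5 | {(2S,3R)-2-[3-methoxy-4-(triisopropylsilyloxy)phenyl]-4-methylideneoxolan-3-yl}methanol | COc1cc([C@H]2OCC(=C)[C@@H]2CO)ccc1O[Si](C(C)C)(C(C)C)C(C)C
F7 | step 6 | tert-butyl{[(6S,7R)-6-[3-methoxy-4-(triisopropylsilyloxy)phenyl]-1,5-dioxaspiro[2.4]heptan-7-yl]methoxy}dimethylsilane (either spiro epimer) | COc1cc([C@H]2OCC3(CO3)[C@@H]2CO[Si](C)(C)C(C)(C)C)ccc1O[Si](C(C)C)(C(C)C)C(C)C
F8 | step 9 | [(3R,4R,5S)-4-[(tert-butyldimethylsilyloxy)methyl]-5-[3-methoxy-4-(triisopropylsilyloxy)phenyl]oxolan-3-yl][3-methoxy-4-(triisopropylsilyloxy)phenyl]methanone | COc1cc([C@H]2OC[C@H](C(=O)c3ccc(O[Si](C(C)C)(C(C)C)C(C)C)c(OC)c3)[C@@H]2CO[Si](C)(C)C(C)(C)C)ccc1O[Si](C(C)C)(C(C)C)C(C)C
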